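The readings are simulated with constants of no real substance.

A turnover is the unit I count in: one product made per catalyst charged. The winter run is this same flask, followed so far.

- winter: substrate 20 mM; free catalyst 0.83 mol%; the very flask that is asked about, followed so far
- flask: substrate 20 mM; free catalyst 0.83 mol%; time 2.0 min

winter run (percent of the substrate charged)

| time / s | product / % | substrate / % |
|---|---|---|
| 10.0 | 7.3 | 91.4 |
| 12.0 | 7.4 | 90.7 |
| 20.0 | 11.9 | 88.4 |
| 40.0 | 24.6 | 76.7 |
| 60.0 | 35.8 | 65.4 |

(standard deviation of a reading: 1 percentage point)

- what was read earlier has a scatter of 1 percentage point, one standard deviation

- the product in the flask at 2.0 min, as a percentage of the substrate charged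
- the substrate in the flask at 2.0 min, as a percentage of the substrate charged

*How many turnovers had the winter run made at its last reading?* About 43.1, from 35.8% of product on 0.83 mol% of free catalyst in 60.0 s.

*How many does the charge allow?* 120, so a third of them were used.

*Does the pace hold?* The winter readings leave it open. At 40.0 s a straight line through the origin and the last reading puts product at 23.9%, a pace falling with c(substrate) puts it at 24.7%, and the reading is 24.6%, with a scatter of 1 percentage point.

*Then why bend the line?* That is my judgement, not a reading. I assume that each turnover begins when substrate meets catalyst, so the pace follows c(substrate), a pseudo-first-order law. From 65.4% of substrate left at 60.0 s I read the turnover constant 51.2 min⁻¹: the turnovers per minute of a catalyst with the whole charge of substrate around it.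

*And at 2.0 min?* My estimate is substrate 42.8% and product 57.2%, which is 68.9 turnovers.

The forecast parts from me with 68% product and 32% substrate, reading “a saturated catalyst, roughly zero order in substrate”, close to a straight line through the last two readings.

The flask gives 59.9% product and 39.6% substrate.

    substrate + free catalyst → catalyst intermediate (k = 122 L mol⁻¹ s⁻¹)
    catalyst intermediate ⇌ free catalyst + product (K = 0.0260 M, k = 1.16 s⁻¹)

That is 72.2 turnovers against my 68.9, and the turnover constant read back from the substrate left is 55.8 min⁻¹, larger than my 51.2 min⁻¹. On a neighbouring flask with the same charges, read at 3.0 min, my constant gives 28.0% substrate and 72.0% product, or 86.8 turnovers. That neighbour holds 22.6% substrate and 76.9% product, which is 92.7 turnovers.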